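**Plan**

- Retrosynthesis: the C8 ester, the C11 acetate and the C11 methyl are removed first. The target γ-lactone is cut at C7–C11 and O6–C12, back to a C6 cyclohexanone and a glyoxylate. The vinyl (C1=C2) and isopropenyl (C4=C3) groups are folded back into a temporary γ-lactone C1(=O)–O–C4. Last, C8–C9 and C5–C10 are cut together.
- Enabling feature: in the cyclohexane, C9H2–C10(CH3)(vinyl) sits next to C5–isopropenyl, and the two alkenyl groups are cis. This is a methacrylate (C9=C10, carbonyl C1) tied through C1–O–C4 to a diene C5=C6–C7=C8 whose C8 carries the later oxygen as boron.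
- Forward: a linear dienyl methacrylate gives the cyclohexene and the tether lactone in one cycloaddition. Then C8–B becomes C8–O, the tether carboxylate is moved to O6 by iodolactonisation, isopropenyl and vinyl are unveiled, C6 becomes a ketone, the target lactone is built by aldol and reduction, C11 receives methyl and acetate, and C8 is esterified.
- Stereochemistry: the carbinol C4 of (R)-but-3-yn-2-ol (destroyed later) sets the face of the cycloaddition, which fixes C5, C10 and C8 at once. C7 follows under thermodynamic control, C6 from a bulky hydride, C11 from convex-face methylation.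

Key step: step 4

Remark: locants follow the elemane skeleton (C10 quaternary with methyl and vinyl C1=C2; C5 with isopropenyl C4; C6–O; C7; C8–O; C9H2; C11/C12 lactone α-carbon and carbonyl), β is the ring face of the C10 methyl, and (R)-but-3-yn-2-ol, the bromovinyl MIDA boronate, methacryloyl chloride, ethyl glyoxylate and 3-methylbut-3-enoic acid are taken as commercial.

**Route**

Step 1
Reactants: 1 (R)-but-3-yn-2-ol; 2 (E)-2-bromovinylboronic acid MIDA ester
Product: 3 (2R,5E)-6-(MIDA-boryl)hex-5-en-3-yn-2-ol
Conditions: PdCl2(PPh3)2 (5 mol %), CuI (10 mol %), Et3N, THF, rt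
Reagents that add atoms: none
Why: Sonogashira coupling of the terminal alkyne with the (E)-vinyl bromide should proceed with retention of the alkene geometry and leave the sp3-boron MIDA cage and the carbinol centre untouched.

Step 2
Reactants: 3 (2R,5E)-6-(MIDA-boryl)hex-5-en-3-yn-2-ol
Product: 4 (2R,3Z,5E)-6-(MIDA-boryl)hexa-3,5-dien-2-ol
Conditions: H2 (1 atm), Pd/CaCO3 poisoned with Pb(OAc)2, quinoline, EtOAc, rt
Reagents that add atoms: none
Why: Lindlar-type syn semi-hydrogenation of the internal alkyne should give the (Z)-alkene, so that C4 becomes the "inside" substituent of the (3Z,5E)-diene while the vinylboronate double bond is not reduced.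

Step 3
Reactants: 4 (2R,3Z,5E)-6-(MIDA-boryl)hexa-3,5-dien-2-ol; 5 methacryloyl chloride
Product: 6 (2R,3Z,5E)-6-(MIDA-boryl)hexa-3,5-dien-2-yl methacrylate
Conditions: Et3N, DMAP (cat.), CH2Cl2, 0 °C
Reagents that add atoms: none
Why: O-acylation of the secondary alcohol by the acid chloride under nucleophilic catalysis installs the tethered dienophile without touching the C4 stereocentre.

Step 4
Reactants: 6 (2R,3Z,5E)-6-(MIDA-boryl)hexa-3,5-dien-2-yl methacrylate
Product: 7 cis-fused tether lactone 3,7a-dimethyl-6-(MIDA-boryl)-3a,6,7,7a-tetrahydroisobenzofuran-1(3H)-one (C4 R; H5 and C10-CH3 and C4-CH3 and boron all β; C6=C7 alkene)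
Conditions: o-dichlorobenzene/MeCN, BHT (cat.), 160 °C, sealed tube, 5 mM
Reagents that add atoms: none
Why: A thermal, concerted but asynchronous [4+2] cycloaddition (type 1 intramolecular Diels–Alder of an ester-tethered 1,6,8-nonatriene, the closest known class being dienyl acrylates) should join C9 of the methacrylate to C8 and C10 to C5. The cyclohexene closes by the cycloaddition itself and the five-membered lactone closes in the fused mode through the C5–C10 bond, the three-atom tether (C4, O, C1) excluding the bridged regiochemistry. Because C4 sits "inside" on the (Z)-C5=C6 bond, only the transition state with the tether carbonyl exo to the diene is within reach, which gives the cis ring fusion (C1 and C4 on one face, H5 and the C10 methyl on the other) and creates the quaternary C10. The (E)-boryl group, being "outside", ends syn to the endo methyl, so C8–B is trans to the tether, which is the later C8–O configuration. The (R)-carbinol C4 fixes the diene face: allylic 1,3-strain keeps C4–H in the diene plane and the C4 methyl away from the incoming dienophile, so the three new centres arise in one enantiomeric series. The step needs the cycloaddition to outrun the 1,5-hydrogen shift of the (Z)-diene and acrylate polymerisation, which high dilution, a radical inhibitor and the activated, tether-bound dienophile are expected to secure.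

Step 5
Reactants: 7 cis-fused tether lactone with 8β-MIDA-boryl group
Product: 8 cis-fused tether lactone 6-hydroxy-3,7a-dimethyl-3a,6,7,7a-tetrahydroisobenzofuran-1(3H)-one (8β-OH)
Conditions: aq. NaHCO3, THF/MeOH, then 30% H2O2, 0 °C to rt
Reagents that add atoms: hydrogen peroxide (OO)
Why: Mild aqueous base should open the MIDA cage and peroxide should oxidise the C–B bond with retention (boronate oxidation), so that C8 carries the β-hydroxyl while the hindered lactone survives the buffered medium.

Step 6
Reactants: 8 cis-fused tether lactone with 8β-OH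
Product: 9 8β-(tert-butyldimethylsilyloxy) tether lactone
Conditions: TBSCl, imidazole, DMF, rt
Reagents that add atoms: tert-butyldimethylsilyl chloride (CC(C)(C)[Si](C)(C)Cl)
Why: Silylation of the secondary allylic alcohol protects O8 against the hydroxide, oxidant, ylide and enolate steps that follow.

Step 7
Reactants: 9 8β-(tert-butyldimethylsilyloxy) tether lactone
Product: 11 bridged iodolactone (C1(=O)–O6 γ-lactone; O6 α; 7β-iodo; 8β-OTBS; C5 bearing (R)-1-hydroxyethyl), via lithium seco-carboxylate 10 (not isolated)
Conditions: LiOH, THF/H2O, 40 °C; then NaHCO3, I2, KI, 0 °C, dark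
Reagents that add atoms: lithium hydroxide ([Li+].[OH-]); iodine (II)
Why: Saponification frees the C1 carboxylate, which should open the iodonium ion of C6=C7 at C6 from its own α face (iodolactonisation of a cyclohex-3-enecarboxylate, anti addition), placing oxygen regioselectively at C6 with iodine β at C7 and releasing the tether carbinol C4–OH.

Step 8
Reactants: 11 bridged iodolactone
Product: 12 bridged lactone alcohol (C7 now CH2)
Conditions: Bu3SnH, AIBN (cat.), benzene, 80 °C
Reagents that add atoms: none
Why: Radical chain dehalogenation with the tin hydride should remove the C7 iodine without affecting the lactone or the silyl ether.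

Step 9
Reactants: 12 bridged lactone alcohol
Product: 13 bridged lactone methyl ketone (C5-acetyl)
Conditions: Dess–Martin periodinane, NaHCO3, CH2Cl2, rt
Reagents that add atoms: none
Why: Dess–Martin oxidation of the secondary alcohol gives the methyl ketone and thereby erases the relay centre C4 once it has done its work.

Step 10
Reactants: 13 bridged lactone methyl ketone
Product: 14 bridged lactone with C5-isopropenyl group
Conditions: Zn, CH2Br2, TiCl4, THF/CH2Cl2, 0 °C to rt
Reagents that add atoms: dibromomethane (BrCBr)
Why: Takai–Lombardo methylenation should convert the methyl ketone into the isopropenyl group under non-basic conditions, which avoids β-elimination of the lactone oxygen at C6 and leaves the lactone carbonyl untouched.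

Step 11
Reactants: 14 bridged lactone with C5-isopropenyl group
Product: 15 bridged lactol (C1 hemiacetal, both anomers)
Conditions: i-Bu2AlH, CH2Cl2, −78 °C
Reagents that add atoms: none
Why: Partial reduction of the γ-lactone by a single hydride at low temperature should stop at the lactol because the aluminium hemiacetal is stable at −78 °C.

Step 12
Reactants: 15 bridged lactol
Product: 16 8β-(tert-butyldimethylsilyloxy)-5βH-elema-1,3-dien-6α-ol
Conditions: Ph3PCH3Br, KOt-Bu, THF, 0 to 50 °C
Reagents that add atoms: methyltriphenylphosphonium bromide (C[P+](c1ccccc1)(c1ccccc1)c1ccccc1.[Br-])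
Why: Wittig methylenation of the open hydroxy-aldehyde form of the lactol turns C1 into the vinyl group and releases the 6α-hydroxyl, and the aldehyde carbon has no α-hydrogen so no centre can epimerise.

Step 13
Reactants: 16 8β-(tert-butyldimethylsilyloxy)-5βH-elema-1,3-dien-6α-ol
Product: 17 8β-(tert-butyldimethylsilyloxy)-5βH-elema-1,3-dien-6-one
Conditions: Dess–Martin periodinane, NaHCO3, CH2Cl2, 0 °C to rt
Reagents that add atoms: none
Why: Buffered Dess–Martin oxidation should give the C6 ketone without moving the β,γ-double bond of the isopropenyl group into conjugation.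

Step 14
Reactants: 17 8β-(tert-butyldimethylsilyloxy)-5βH-elema-1,3-dien-6-one; 18 ethyl glyoxylate
Product: 20 aldol adduct ethyl 2-hydroxy-2-(C7-yl)acetate of ketone 17 (C7 side chain α and equatorial; C11 epimers), via pyrrolidine enamine 19 (not isolated)
Conditions: pyrrolidine (0.3 equiv), AcOH (0.3 equiv), CH2Cl2, rt
Reagents that add atoms: none
Why: Amine-catalysed direct aldol addition through the enamine at the less substituted α-carbon C7 is reversible, so the side chain should settle equatorial at C7, trans to the 8β-silyloxy group that the cis-1,3 C10 methyl locks equatorial, while C5 is not enolised and the C11 configuration does not matter at this stage.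

Step 15
Reactants: 20 aldol adduct
Product: 22 8β-(tert-butyldimethylsilyloxy)-11-hydroxy-13-nor-elema-1,3-dien-12,6α-olide (cis-fused lactone; C11 epimers), via hydroxy ester 21 (not isolated)
Conditions: LiBH(s-Bu)3, THF, −78 °C; aq. NH4Cl; then PPTS (cat.), benzene, 50 °C
Reagents that add atoms: none
Why: The bulky hydride should attack the doubly flanked C6 ketone from the equatorial β direction, the axial α face being blocked by the axial vinyl group, to give the axial 6α-alkoxide that closes the cis-fused γ-lactone onto the ethyl ester (reduction–lactonisation), whereas a minor C7 epimer would be trans-diaxial and could not lactonise.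

Step 16
Reactants: 22 α-hydroxy lactone
Product: 25 8β-(tert-butyldimethylsilyloxy)-11-acetoxy-elema-1,3-dien-12,6α-olide (C11 methyl syn to H7), via dilithium enediolate 23 (not isolated), via lithium alkoxide 24 (not isolated)
Conditions: LiN(i-Pr)2 (2.3 equiv), THF, −78 to −40 °C; MeI, −78 °C; then Ac2O, −78 to 0 °C
Reagents that add atoms: iodomethane (CI); acetic anhydride (CC(=O)OC(C)=O)
Why: The planar enediolate of the α-hydroxy lactone should be C-methylated on the convex face (syn to H6 and H7, away from the six-membered ring), which sets C11 with the methyl exo and the oxygen endo whatever the C11 configuration of 22, and the tertiary lithium alkoxide is then acetylated in the same flask (dianion alkylation of an α-hydroxy ester followed by O-acylation).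

Step 17
Reactants: 25 silyl-protected acetoxy lactone
Product: 26 8β-hydroxy-11-acetoxy-elema-1,3-dien-12,6α-olide
Conditions: HF·pyridine, THF/pyridine, 0 °C to rt
Reagents that add atoms: none
Why: Buffered fluoride should cleave the secondary silyl ether through Si–F bond formation while the tertiary acetate, the lactone and the 1,1-disubstituted alkene stay intact.

Step 18
Reactants: 26 8β-hydroxy-11-acetoxy-elema-1,3-dien-12,6α-olide; 27 3-methylbut-3-enoic acid
Product: 28 target CNP0106639.1
Conditions: N,N'-diisopropylcarbodiimide, DMAP (5 mol %), CH2Cl2, 0 °C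
Reagents that add atoms: none
Why: Steglich esterification at low temperature with little DMAP should acylate the equatorial 8β-hydroxyl with retention at C8 while keeping the β,γ-double bond of the acid out of conjugation.

**Compound list**

1 | (R)-but-3-yn-2-ol | C[C@@H](O)C#C | starting material
2 | (E)-2-bromovinylboronic acid MIDA ester | CN1CC(=O)OB(/C=C/Br)OC(=O)C1 | starting material
3 | (2R,5E)-6-(MIDA-boryl)hex-5-en-3-yn-2-ol | C[C@@H](O)C#C/C=C/B1OC(=O)CN(C)CC(=O)O1 | intermediate
4 | (2R,3Z,5E)-6-(MIDA-boryl)hexa-3,5-dien-2-ol | C[C@@H](O)/C=C\C=C\B1OC(=O)CN(C)CC(=O)O1 | intermediate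
5 | methacryloyl chloride | C=C(C)C(=O)Cl | starting material
6 | (2R,3Z,5E)-6-(MIDA-boryl)hexa-3,5-dien-2-yl methacrylate | C[C@@H](OC(=O)C(C)=C)/C=C\C=C\B1OC(=O)CN(C)CC(=O)O1 | intermediate
7 | cis-fused tether lactone, 8β-MIDA-boryl cycloadduct | C[C@H]1OC(=O)[C@]2(C)C[C@@H](B3OC(=O)CN(C)CC(=O)O3)C=C[C@H]12 | intermediate
8 | cis-fused tether lactone, 8β-hydroxy | C[C@H]1OC(=O)[C@]2(C)C[C@@H](O)C=C[C@H]12 | intermediate
9 | cis-fused tether lactone, 8β-OTBS | C[C@H]1OC(=O)[C@]2(C)C[C@@H](O[Si](C)(C)C(C)(C)C)C=C[C@H]12 | intermediate
10 | lithium seco-carboxylate (C1 carboxylate, C4–OH free) | C[C@@H](O)[C@H]1C=C[C@H](O[Si](C)(C)C(C)(C)C)C[C@@]1(C)C(=O)[O-].[Li+] | intermediate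
11 | bridged iodolactone (O6 α, 7β-I) | C[C@@H](O)[C@H]1[C@H]2OC(=O)[C@]1(C)C[C@@H](O[Si](C)(C)C(C)(C)C)[C@H]2I | intermediate
12 | bridged lactone alcohol | C[C@@H](O)[C@H]1[C@H]2OC(=O)[C@]1(C)C[C@@H](O[Si](C)(C)C(C)(C)C)C2 | intermediate
13 | bridged lactone methyl ketone | CC(=O)[C@H]1[C@H]2OC(=O)[C@]1(C)C[C@@H](O[Si](C)(C)C(C)(C)C)C2 | intermediate
14 | bridged lactone with isopropenyl group | C=C(C)[C@H]1[C@H]2OC(=O)[C@]1(C)C[C@@H](O[Si](C)(C)C(C)(C)C)C2 | intermediate
15 | bridged lactol | C=C(C)[C@H]1[C@H]2OC(O)[C@]1(C)C[C@@H](O[Si](C)(C)C(C)(C)C)C2 | intermediate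
16 | 8β-(tert-butyldimethylsilyloxy)-5βH-elema-1,3-dien-6α-ol | C=C[C@]1(C)C[C@@H](O[Si](C)(C)C(C)(C)C)C[C@H](O)[C@@H]1C(C)=C | intermediate
17 | 8β-(tert-butyldimethylsilyloxy)-5βH-elema-1,3-dien-6-one | C=C[C@]1(C)C[C@@H](O[Si](C)(C)C(C)(C)C)CC(=O)[C@@H]1C(C)=C | intermediate
18 | ethyl glyoxylate | CCOC(=O)C=O | starting material
19 | pyrrolidine enamine of 17 (C6=C7) | C=C[C@]1(C)C[C@@H](O[Si](C)(C)C(C)(C)C)C=C(N2CCCC2)[C@@H]1C(C)=C | intermediate
20 | aldol adduct (C7 side chain α, C11 epimers) | C=C[C@]1(C)C[C@@H](O[Si](C)(C)C(C)(C)C)[C@H](C(O)C(=O)OCC)C(=O)[C@@H]1C(C)=C | intermediate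
21 | 6α-hydroxy ester | C=C[C@]1(C)C[C@@H](O[Si](C)(C)C(C)(C)C)[C@H](C(O)C(=O)OCC)[C@H](O)[C@@H]1C(C)=C | intermediate
22 | cis-fused α-hydroxy lactone (C11 epimers) | C=C[C@]1(C)C[C@@H](O[Si](C)(C)C(C)(C)C)[C@H]2[C@H](OC(=O)C2O)[C@@H]1C(C)=C | intermediate
23 | dilithium enediolate of 22 | C=C[C@]1(C)C[C@@H](O[Si](C)(C)C(C)(C)C)[C@H]2[C@H](OC([O-])=C2[O-])[C@@H]1C(C)=C.[Li+].[Li+] | intermediate
24 | lithium alkoxide of the C11-methylated lactone | C=C[C@]1(C)C[C@@H](O[Si](C)(C)C(C)(C)C)[C@H]2[C@H](OC(=O)[C@@]2(C)[O-])[C@@H]1C(C)=C.[Li+] | intermediate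
25 | 8β-OTBS 11-acetoxy lactone | C=C[C@]1(C)C[C@@H](O[Si](C)(C)C(C)(C)C)[C@H]2[C@H](OC(=O)[C@@]2(C)OC(C)=O)[C@@H]1C(C)=C | intermediate
26 | 8β-hydroxy 11-acetoxy lactone | C=C[C@]1(C)C[C@@H](O)[C@H]2[C@H](OC(=O)[C@@]2(C)OC(C)=O)[C@@H]1C(C)=C | intermediate
27 | 3-methylbut-3-enoic acid | C=C(C)CC(=O)O | starting material
28 | CNP0106639.1 | C=C[C@]1(C)C[C@@H](OC(=O)CC(=C)C)[C@H]2[C@H](OC(=O)[C@@]2(C)OC(C)=O)[C@@H]1C(=C)C | target

**Count**

Total steps: 18. Longest linear sequence: 18 steps (1 to 28).

**Steps most likely to fail**

Step 4. The (Z)-diene may undergo a thermal 1,5-hydrogen shift from C4 to C8, or the methacrylate may polymerise, faster than the cycloaddition proceeds; the boronate cage may also degrade at 160 °C. The fallback replaces the thermal reaction by a cationic cycloaddition at low temperature and sets out from 4. Transacetalisation with methacrolein dimethyl acetal (PPTS, benzene) should give the mixed methyl acetal F1. TMSOTf (cat., CH2Cl2, −78 °C) should ionise the methoxy group to a tethered 2-alkoxyallyl cation, which closes through the same tether atoms and the same exo geometry to the cyclic methyl acetal F2. Oxidation of the acetal carbon with CrO3/H2SO4 in acetone returns to the route at 7.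

Step 14. Enamine formation on the hindered ketone may be sluggish and equilibration at C7 incomplete; the β-silyloxy group may be lost, or the isopropenyl double bond may move into conjugation. The fallback sets C7 by protonation instead of by C–C bond formation and sets out from 17. Kinetic aldol addition (LiN(i-Pr)2, then 18) and elimination (MsCl, Et3N) should give the (E)-alkylidene keto ester F3, in which C7 is no longer a stereocentre. Zn/AcOH reduction of the ene-1,4-dicarbonyl unit, with ketonisation by axial protonation, should give the keto ester F4 with the CH2CO2Et chain equatorial. LiBH(s-Bu)3 reduction and lactonisation should give the cis-fused lactone F5. Enolate hydroxylation (LiN(i-Pr)2, then 2-(phenylsulfonyl)-3-phenyloxaziridine) comes back to the route at 22.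

Step 16. The second deprotonation may be incomplete, O-methylation may compete with C-methylation of the dianion, or acyl transfer may occur during the in-situ acetylation. The fallback uses a protected mono-anion and a late acetylation and sets out from 22. TESOTf/2,6-lutidine should give the 11-O-triethylsilyl ether F6. LiN(i-Pr)2/MeI should methylate its enolate on the convex face to the 11-methyl silyl ether F7. Buffered TBAF/AcOH should remove both silyl groups to give the 8β,11-diol lactone F8. Carbodiimide esterification of the secondary 8β-hydroxyl with 27 should give the 11-hydroxy ester F9. Acetylation of the tertiary hydroxyl (Ac2O, DMAP, Et3N) comes back to the route at 28.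

Further compounds
F1 | step 4 | mixed methyl acetal of methacrolein with dienol 4 | C[C@@H](OC(OC)C(C)=C)/C=C\C=C\B1OC(=O)CN(C)CC(=O)O1
F2 | step 4 | cyclic methyl acetal corresponding to lactone 7 | C[C@H]1OC(OC)[C@]2(C)C[C@@H](B3OC(=O)CN(C)CC(=O)O3)C=C[C@H]12
F3 | step 14 | (E)-alkylidene keto ester | C=C[C@]1(C)C[C@@H](O[Si](C)(C)C(C)(C)C)/C(=C\C(=O)OCC)C(=O)[C@@H]1C(C)=C
F4 | step 14 | keto ester with equatorial CH2CO2Et at C7 | C=C[C@]1(C)C[C@@H](O[Si](C)(C)C(C)(C)C)[C@H](CC(=O)OCC)C(=O)[C@@H]1C(C)=C
F5 | step 14 | cis-fused lactone unsubstituted at C11 | C=C[C@]1(C)C[C@@H](O[Si](C)(C)C(C)(C)C)[C@H]2[C@H](OC(=O)C2)[C@@H]1C(C)=C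
F6 | step 16 | 11-O-triethylsilyl ether of 22 | C=C[C@]1(C)C[C@@H](O[Si](C)(C)C(C)(C)C)[C@H]2[C@H](OC(=O)C2O[Si](CC)(CC)CC)[C@@H]1C(C)=C
F7 | step 16 | 11-methyl 11-O-triethylsilyl lactone | C=C[C@]1(C)C[C@@H](O[Si](C)(C)C(C)(C)C)[C@H]2[C@H](OC(=O)[C@@]2(C)O[Si](CC)(CC)CC)[C@@H]1C(C)=C
F8 | step 16 | 8β,11-diol lactone | C=C[C@]1(C)C[C@@H](O)[C@H]2[C@H](OC(=O)[C@@]2(C)O)[C@@H]1C(C)=C
F9 | step 16 | 8β-(3-methylbut-3-enoyloxy)-11-hydroxy lactone | C=C[C@]1(C)C[C@@H](OC(=O)CC(C)=C)[C@H]2[C@H](OC(=O)[C@@]2(C)O)[C@@H]1C(C)=C
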